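**Plan**

1. Locants used throughout: C1 (angular, methyl-bearing) – C2 – C3 – C4 (tertiary carbinol carrying the isopropyl group) – C5 (ring-fusion CH) close the cyclopentane ring A; C5 – C6 (anisoate) – C7 – C8 (vinylic methyl) = C9 – C10 (angelate) – C1 close the cycloheptene ring B; β is the face of the C1 methyl, α the other face.
2. Enabling feature: in ring B the C7–C8 bond lies across the ring from C1, so if C5 and C10 are bonded instead, C1/C5/C10 form a cyclopropane that carries a C6=C7 enol ether on C5 and a C9=C8 propenyl group on C10, and ring B is the [3,3] product of that cis-dialkenylcyclopropane.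
3. Retrosynthetic cuts, in order: the two ester C–O bonds; C10–O with C8=C9 (back to a C9=C10 alkene via its epoxide); C6–H and C4–isopropyl (back to a 1,3-dicarbonyl masked as a silyl enol ether); C7–C8 (Cope, restoring C5–C10); C5–C1 and C5–C10 (carbenoid cyclopropanation); the C3–C2 bond (diketone dianion alkylation); the C1=C10 alkene (Wittig).
4. Forward order: open-chain dienyl diazo diketone, enol silylation at the open-chain stage, ring A together with the cyclopropane in one intramolecular cyclopropanation, ring B by Cope rearrangement, then functional-group work on the bicycle.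
5. Stereochemistry: C1 from the chiral dirhodium catalyst and carried through unchanged; C4 from α-face organocerium addition; C5 by equilibration; C6 by hydroxyl-directed hydride delivery; C10 by α-epoxidation, SN2 opening and syn-elimination; alkene geometry from the Wittig step (E,E) and from angelic acid (Z).

Key step: step 8

Remark: the sense of induction of Rh2(PTAD)4, dirhodium tetrakis[(1-adamantyl)(phthalimido)acetate], in this intramolecular case cannot be assigned in advance; the catalyst enantiomer that gives 10 in step 7 is chosen by trial.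

**Route**

Step 1
Reactants: 1 (E)-but-2-enal (crotonaldehyde); 2 ethyl 2-(triphenylphosphoranylidene)propanoate
Product: 3 ethyl (2E,4E)-2-methylhexa-2,4-dienoate
Conditions: CH2Cl2, 23 °C
Reagents that add atoms: none
Why: Wittig olefination with a stabilised α-branched ylide is reliably E-selective, so the new trisubstituted alkene forms E while the E-alkene of the enal is untouched.

Step 2
Reactants: 3 ethyl (2E,4E)-2-methylhexa-2,4-dienoate
Product: 4 (2E,4E)-2-methylhexa-2,4-dien-1-ol
Conditions: i-Bu2AlH, CH2Cl2, −78 → 0 °C; aq. potassium sodium tartrate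
Reagents that add atoms: none
Why: 1,2-reduction of the conjugated ester by the aluminium hydride (ester to allylic alcohol) leaves the diene and its geometry intact.

Step 3
Reactants: 4 (2E,4E)-2-methylhexa-2,4-dien-1-ol
Product: 5 (2E,4E)-1-bromo-2-methylhexa-2,4-diene
Conditions: PBr3, Et2O, −10 → 0 °C; used crude
Reagents that add atoms: phosphorus tribromide, BrP(Br)Br
Why: Substitution of the activated primary allylic hydroxyl by bromide (alcohol-to-bromide conversion) should give the conjugated primary bromide, the thermodynamically preferred allylic isomer, which is used at once.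

Step 4
Reactants: 5 (2E,4E)-1-bromo-2-methylhexa-2,4-diene; 6 pentane-2,4-dione
Product: 7 (7E,9E)-7-methylundeca-7,9-diene-2,4-dione
Conditions: 6, NaH then n-BuLi, THF, 0 °C; 5, 0 → 23 °C; AcOH quench
Reagents that add atoms: none
Why: The 1,3-dianion of the β-diketone reacts at its terminal, more basic carbon and the primary dienylic bromide is displaced directly (β-diketone dianion γ-alkylation), which joins C3 to C2.

Step 5
Reactants: 7 (7E,9E)-7-methylundeca-7,9-diene-2,4-dione
Product: 8 (7E,9E)-3-diazo-7-methylundeca-7,9-diene-2,4-dione
Conditions: p-ABSA, Et3N, MeCN, 0 → 23 °C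
Reagents that add atoms: 4-acetamidobenzenesulfonyl azide (p-ABSA), CC(=O)Nc1ccc(cc1)S(=O)(=O)N=[N+]=[N-]
Why: Regitz diazo transfer to the doubly activated methylene of a 1,3-diketone proceeds under mild amine base and does not touch the diene.

Step 6
Reactants: 8 (7E,9E)-3-diazo-7-methylundeca-7,9-diene-2,4-dione
Product: 9 (7E,9E)-2-[(tert-butyldimethylsilyl)oxy]-3-diazo-7-methylundeca-1,7,9-trien-4-one
Conditions: LiN(SiMe3)2, THF, −78 °C; TBSOTf, −78 °C; Et3N quench
Reagents that add atoms: tert-butyldimethylsilyl trifluoromethanesulfonate (TBSOTf), CC(C)(C)[Si](C)(C)OS(=O)(=O)C(F)(F)F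
Why: Kinetic deprotonation by the hindered lithium amide should take a methyl proton in preference to the methylene protons on the other flank, as in open-chain 2-alkanones, and O-silylation of the lithium enolate then fixes the 1-silyloxyvinyl group on the diazo carbon (kinetic enolate trapping, the known way to silyloxyvinyl diazo carbonyl compounds), so the choice of which carbonyl becomes the enol ether is made before any ring exists.

Step 7
Reactants: 9 (7E,9E)-2-[(tert-butyldimethylsilyl)oxy]-3-diazo-7-methylundeca-1,7,9-trien-4-one
Product: 10 (1S,5R,6R)-1-{1-[(tert-butyldimethylsilyl)oxy]ethenyl}-5-methyl-6-[(1E)-prop-1-en-1-yl]bicyclo[3.1.0]hexan-2-one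
Conditions: Rh2(PTAD)4 (1 mol %, the enantiomer that gives the drawn configuration), hexanes, −20 → 23 °C, slow addition of 9; kept at or below 23 °C
Reagents that add atoms: none
Why: Loss of N2 gives a silyloxyvinyl (donor/acceptor) carbenoid that adds stereospecifically to the proximal trisubstituted E-alkene in the five-membered-ring mode (intramolecular cyclopropanation), the tether forcing the ring ketone endo and the silyloxyvinyl group exo, hence cis to the C1 methyl and, because the alkene is E, cis to the propenyl group, while the chiral carboxylate ligands choose the alkene face and so set C1, C5 and C10 together.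

Step 8
Reactants: 10 (1S,5R,6R)-1-{1-[(tert-butyldimethylsilyl)oxy]ethenyl}-5-methyl-6-[(1E)-prop-1-en-1-yl]bicyclo[3.1.0]hexan-2-one
Product: 11 (3aR,6R)-8-[(tert-butyldimethylsilyl)oxy]-3a,6-dimethyl-3,3a,6,7-tetrahydroazulen-1(2H)-one
Conditions: PhMe (0.5% Et3N), 110 °C, sealed tube, base-washed glass
Reagents that add atoms: none
Why: The cis-dialkenylcyclopropane rearranges in a concerted suprafacial [3,3] shift through a boat-like transition state in which the silyloxyvinyl and propenyl groups fold over the three-membered ring, the strained C5–C10 bond opening as C7–C8 forms and the π bonds moving to C5=C6 and C9=C10. The closest known reaction type is the thermal divinylcyclopropane–cycloheptadiene (Cope) rearrangement of cis-2-alkenylcyclopropyl silyl enol ethers, including those formed from silyloxyvinyl carbenoids and dienes. Ring B closes as a seven-membered ring by three-to-seven ring expansion, that is by joining the alkene termini C7 and C8 while cyclopropane carbon C1 stays as the angular carbon shared with the existing ring A. C1 passes through untouched, and the one new stereocentre, C8, is fixed by the E geometry of the propenyl group, whose methyl must point away from the cyclopropane in the boat and so ends trans to the C1 methyl (6R); this centre is erased in step 13. The step needs the two alkenyl groups cis, which the tether and the E-alkene built in during step 7, and it needs the [3,3] shift to outrun the homodienyl 1,5-hydrogen shift of the syn C1 methyl and ionic cyclopropane opening: the electron-rich silyl enol ether and strain release favour the Cope path, the bulky silyloxy group prefers the outward rotamer that puts C7 over the ring, and neutral base-washed conditions suppress ionisation, the syn methyl being the reason heating is needed at all. The product is a vinylogous silyl ester with C4 as a free ketone and C6 as a silyl enol ether, so the two carbonyl carbons are chemically distinct for what follows.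

Step 9
Reactants: 11 (3aR,6R)-8-[(tert-butyldimethylsilyl)oxy]-3a,6-dimethyl-3,3a,6,7-tetrahydroazulen-1(2H)-one; 12 isopropylmagnesium chloride
Product: 15 trans-fused β-hydroxy ketone (4β-hydroxy-4α-isopropyl-1β,8α-dimethyl-5αH ring A/ring B bicycle with C6 ketone and C9=C10 alkene), via carbinol silyl enol ether 13 (not isolated), via cis-fused 5-epi ketone 14 (not isolated)
Conditions: CeCl3, 12, THF, −78 °C; AcOH then TBAF, −78 → 0 °C; work-up; DBU (0.2 equiv), CH2Cl2, 23 °C
Reagents that add atoms: none
Why: The organocerium reagent should add 1,2 to the vinylogous ester carbonyl without enolising C3 and from the α face, because the C1 methyl projects its hydrogens over the β face of ring A whereas the α face carries only the planar vinylic C10–H turned away from C4; buffered fluoride then unveils the C6 ketone without the acid that would trigger Stork–Danheiser loss of the tertiary hydroxyl, and catalytic DBU equilibrates C5 to the trans-fused epimer, expected to be the more stable because C6 then lies cis to the small hydrogen-bonding hydroxyl and trans to the isopropyl group.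

Step 10
Reactants: 15 trans-fused β-hydroxy ketone
Product: 16 4β,6α-diol (4α-isopropyl-1β,8α-dimethyl-5αH bicycle with C9=C10 alkene)
Conditions: Me4NBH(OAc)3, MeCN/AcOH (1:1), −20 → 0 °C
Reagents that add atoms: none
Why: In the Evans–Saksena reduction the C4 hydroxyl exchanges onto boron and delivers hydride internally to the β face of the C6 carbonyl, giving the 4,6-anti diol with the 6α-hydroxyl, while external reduction by this mild hydride is negligible.

Step 11
Reactants: 16 4β,6α-diol; 17 4-methoxybenzoyl chloride
Product: 18 6α-(4-methoxybenzoyl)oxy 4β-alcohol with C9=C10 alkene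
Conditions: Et3N, DMAP (cat.), CH2Cl2, 0 → 23 °C
Reagents that add atoms: none
Why: DMAP-catalysed acylation takes the secondary C6 hydroxyl and leaves the hindered tertiary C4 hydroxyl untouched.

Step 12
Reactants: 18 6α-anisoate with C9=C10 alkene
Product: 19 9α,10α-epoxide of 18
Conditions: mCPBA, NaHCO3, CH2Cl2, 0 °C
Reagents that add atoms: 3-chloroperoxybenzoic acid (mCPBA), OOC(=O)c1cccc(Cl)c1
Why: In the Prilezhaev epoxidation the peracid should approach C9=C10 from the α face, anti to the pseudoaxial C1 methyl on the adjacent quaternary carbon and to the pseudoaxial β C8–H, the C8 methyl being pseudoequatorial, which places the future C10 oxygen on the α face.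

Step 13
Reactants: 19 9α,10α-epoxide
Product: 22 10α-allylic alcohol (4β,10α-dihydroxy 6α-anisoate with C8=C9 alkene), via hydroxy selenide 20 (not isolated), via selenoxide 21 (not isolated)
Conditions: (PhSe)2, NaBH4, EtOH, 23 → 60 °C; then THF, 30% H2O2, 0 → 23 °C
Reagents that add atoms: none
Why: Phenylselenolate should open the epoxide by SN2 attack at C9 from the β face (C10 is neopentylic and screened by the C1 methyl), which puts selenium cis to the β C8–H, and oxidation to the selenoxide followed by syn-elimination away from the carbinol carbon (selenoxide elimination) forms the C8=C9 alkene, erases C8 and leaves the 10α-hydroxyl.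

Step 14
Reactants: 22 10α-allylic alcohol; 23 angelic acid ((2Z)-2-methylbut-2-enoic acid)
Product: 24 target, (3R,3aS,4S,8R,8aS)-3-hydroxy-6,8a-dimethyl-8-{[(2Z)-2-methylbut-2-enoyl]oxy}-3-(propan-2-yl)-1,2,3,3a,4,5,8,8a-octahydroazulen-4-yl 4-methoxybenzoate
Conditions: 23, 2,4,6-Cl3C6H2COCl, Et3N, PhMe, 23 °C; then 22, 80 °C (no DMAP)
Reagents that add atoms: none
Why: Yamaguchi-type mixed-anhydride acylation without a nucleophilic catalyst transfers the angeloyl group to the secondary allylic hydroxyl with retention of the Z geometry, and the tertiary C4 hydroxyl does not react.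

**Compound list**

1 | (E)-but-2-enal (crotonaldehyde) | C/C=C/C=O | starting material
2 | ethyl 2-(triphenylphosphoranylidene)propanoate | CCOC(=O)C(C)=P(c1ccccc1)(c1ccccc1)c1ccccc1 | starting material
3 | ethyl (2E,4E)-2-methylhexa-2,4-dienoate | CCOC(=O)/C(C)=C/C=C/C | intermediate
4 | (2E,4E)-2-methylhexa-2,4-dien-1-ol | OC/C(C)=C/C=C/C | intermediate
5 | (2E,4E)-1-bromo-2-methylhexa-2,4-diene | BrC/C(C)=C/C=C/C | intermediate
6 | pentane-2,4-dione | CC(=O)CC(C)=O | starting material
7 | (7E,9E)-7-methylundeca-7,9-diene-2,4-dione | CC(=O)CC(=O)CC/C(C)=C/C=C/C | intermediate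
8 | (7E,9E)-3-diazo-7-methylundeca-7,9-diene-2,4-dione | CC(=O)C(=[N+]=[N-])C(=O)CC/C(C)=C/C=C/C | intermediate
9 | (7E,9E)-2-[(tert-butyldimethylsilyl)oxy]-3-diazo-7-methylundeca-1,7,9-trien-4-one | C=C(O[Si](C)(C)C(C)(C)C)C(=[N+]=[N-])C(=O)CC/C(C)=C/C=C/C | intermediate
10 | (1S,5R,6R)-1-{1-[(tert-butyldimethylsilyl)oxy]ethenyl}-5-methyl-6-[(1E)-prop-1-en-1-yl]bicyclo[3.1.0]hexan-2-one; bicyclohexane C1, C5, C6 are target C5, C1, C10; silyloxyvinyl, methyl and propenyl all cis on the cyclopropane | C=C(O[Si](C)(C)C(C)(C)C)[C@@]12C(=O)CC[C@]1(C)[C@H]2/C=C/C | intermediate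
11 | (3aR,6R)-8-[(tert-butyldimethylsilyl)oxy]-3a,6-dimethyl-3,3a,6,7-tetrahydroazulen-1(2H)-one; C4 ketone, C5=C6 silyl enol ether, C9=C10 alkene, C8 methyl trans to C1 methyl | C1=C[C@H](C)CC(O[Si](C)(C)C(C)(C)C)=C2[C@]1(C)CCC2=O | intermediate
12 | isopropylmagnesium chloride | CC(C)[Mg]Cl | starting material
13 | carbinol silyl enol ether: 4β-hydroxy-4α-isopropyl adduct of 11, C5=C6 silyl enol ether retained | C1=C[C@H](C)CC(O[Si](C)(C)C(C)(C)C)=C2[C@]1(C)CC[C@@]2(O)C(C)C | intermediate
14 | cis-fused 5-epi ketone: 4β-hydroxy-4α-isopropyl-1β,8α-dimethyl-5βH bicycle, C6 ketone, C9=C10 alkene | C1=C[C@H](C)CC(=O)[C@H]2[C@]1(C)CC[C@@]2(O)C(C)C | intermediate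
15 | trans-fused β-hydroxy ketone: 4β-hydroxy-4α-isopropyl-1β,8α-dimethyl-5αH bicycle, C6 ketone, C9=C10 alkene | C1=C[C@H](C)CC(=O)[C@@H]2[C@]1(C)CC[C@@]2(O)C(C)C | intermediate
16 | 4β,6α-diol: 4α-isopropyl-1β,8α-dimethyl-5αH bicycle, C9=C10 alkene | C1=C[C@H](C)C[C@H](O)[C@@H]2[C@]1(C)CC[C@@]2(O)C(C)C | intermediate
17 | 4-methoxybenzoyl chloride | COc1ccc(cc1)C(Cl)=O | starting material
18 | 6α-(4-methoxybenzoyl)oxy-4β-hydroxy compound, C9=C10 alkene | C1=C[C@H](C)C[C@H](OC(=O)c2ccc(OC)cc2)[C@@H]2[C@]1(C)CC[C@@]2(O)C(C)C | intermediate
19 | 9α,10α-epoxide of 18 | O3[C@@H]1[C@H]3[C@H](C)C[C@H](OC(=O)c2ccc(OC)cc2)[C@@H]2[C@]1(C)CC[C@@]2(O)C(C)C | intermediate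
20 | hydroxy selenide: 10α-hydroxy-9β-(phenylselanyl) compound, 8α-methyl, 8β-H | O[C@@H]1[C@@H]([Se]c3ccccc3)[C@H](C)C[C@H](OC(=O)c2ccc(OC)cc2)[C@@H]2[C@]1(C)CC[C@@]2(O)C(C)C | intermediate
21 | selenoxide of 20 | O[C@@H]1[C@@H]([Se](=O)c3ccccc3)[C@H](C)C[C@H](OC(=O)c2ccc(OC)cc2)[C@@H]2[C@]1(C)CC[C@@]2(O)C(C)C | intermediate
22 | 10α-allylic alcohol: 4β,10α-dihydroxy-6α-(4-methoxybenzoyl)oxy compound, C8=C9 alkene | O[C@@H]1C=C(C)C[C@H](OC(=O)c2ccc(OC)cc2)[C@@H]2[C@]1(C)CC[C@@]2(O)C(C)C | intermediate
23 | angelic acid, (2Z)-2-methylbut-2-enoic acid | C/C=C(/C)C(=O)O | starting material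
24 | (3R,3aS,4S,8R,8aS)-3-hydroxy-6,8a-dimethyl-8-{[(2Z)-2-methylbut-2-enoyl]oxy}-3-(propan-2-yl)-1,2,3,3a,4,5,8,8a-octahydroazulen-4-yl 4-methoxybenzoate | C/C=C(/C)C(=O)O[C@@H]1C=C(C)C[C@H](OC(=O)c2ccc(OC)cc2)[C@@H]2[C@]1(C)CC[C@@]2(O)C(C)C | target

**Totals and risks**

Total step count: 14. Longest linear sequence: 14 steps (1 to 24); 2, 6, 12, 17 and 23 enter as purchased partners.

Steps most likely to fail, riskiest first:

Step 9. The tertiary allylic hydroxyl beside the enol ether may be lost by ionisation (Stork–Danheiser-type dehydration), retro-aldol or E1cB loss may occur during the fluoride and DBU treatment, and convergence at C5 may be incomplete. The fallback sets out from 11 and returns at 15. The same organocerium addition is worked up cold at pH 7 and the crude carbinol is capped with Et3SiOTf and 2,6-lutidine at −78 °C to give the C4 triethylsilyl ether of the carbinol enol ether F2. One equivalent of acetic-acid-buffered TBAF at −78 °C should cleave only the far more labile enol silyl ether and give the β-(triethylsilyloxy) ketone F3. In F3 neither retro-aldol nor loss of hydroxide is possible, so C5 can be equilibrated with DBU without constraint. HF·pyridine in THF/pyridine then frees the tertiary hydroxyl and the sequence rejoins the route at 15.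

Step 7. The dirhodium carboxylate may discriminate the alkene faces poorly in this intramolecular setting, or the diazo compound may be diverted by carbene dimerisation or electrocyclisation before cyclopropanation. The fallback sets out from 8 and returns at 10. The diazo diketone itself is decomposed as an acceptor/acceptor carbenoid with [Cu(MeCN)4]PF6 and a chiral bis(oxazoline) ligand (slow addition, 1,2-dichloroethane, 50 °C) to give (1S,5R,6R)-1-acetyl-5-methyl-6-[(1E)-prop-1-en-1-yl]bicyclo[3.1.0]hexan-2-one F1, which has the same all-cis array. F1 is then enolised kinetically at the acetyl methyl (LiN(SiMe3)2, THF, −78 °C; TBSOTf) to reach 10; on this path the regiochemistry of enolisation (acetyl methyl against ring C3) becomes the point to optimise. In either variant the enantiomeric purity would be raised if needed by recrystallisation at the stage of 16 or 18.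

Step 14. Acylation of the neopentylic allylic C10 hydroxyl may be slow, which gives time for Z-to-E isomerisation of the activated angeloyl group. The fallback sets out from 22 and returns at 24. The hydroxyl is first esterified with 2-[bis(2,2,2-trifluoroethoxy)phosphoryl]propanoic acid (dicyclohexylcarbodiimide, DMAP, CH2Cl2) to give the 10α-phosphonopropanoate F4. The angelate double bond is then built on the ester by Still–Gennari olefination with acetaldehyde (KN(SiMe3)2, 18-crown-6, THF, −78 °C), whose kinetic Z selectivity should give 24 directly.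

**Further compounds**

F1 | step 7 | (1S,5R,6R)-1-acetyl-5-methyl-6-[(1E)-prop-1-en-1-yl]bicyclo[3.1.0]hexan-2-one | CC(=O)[C@@]12C(=O)CC[C@]1(C)[C@H]2/C=C/C
F2 | step 9 | C4 triethylsilyl ether of the carbinol silyl enol ether 13 | C1=C[C@H](C)CC(O[Si](C)(C)C(C)(C)C)=C2[C@]1(C)CC[C@@]2(O[Si](CC)(CC)CC)C(C)C
F3 | step 9 | C4 triethylsilyl ether of the trans-fused β-hydroxy ketone 15 | C1=C[C@H](C)CC(=O)[C@@H]2[C@]1(C)CC[C@@]2(O[Si](CC)(CC)CC)C(C)C
F4 | step 14 | 10α-{2-[bis(2,2,2-trifluoroethoxy)phosphoryl]propanoyl}oxy derivative of 22 | CC(C(=O)O[C@@H]1C=C(C)C[C@H](OC(=O)c2ccc(OC)cc2)[C@@H]2[C@]1(C)CC[C@@]2(O)C(C)C)P(=O)(OCC(F)(F)F)OCC(F)(F)F
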